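## Structural features

Target 7 is an 8–8' (dibenzylbutane) lignan. It is an open chain C7–C8–C8'–C7' in which each inner carbon carries a methyl group (C9, C9') and each outer benzylic CH2 carries a 4-hydroxy-3,5-dimethoxyphenyl ring (ring A on C7, ring B on C7'). The two arenes are the only rings, and the four-carbon chain is their only link. The only stereocentres, C8 and C8', are adjacent and constitutionally identical; the SMILES decodes as (2R,3S), so 7 is the achiral meso (erythro) diastereomer and only the relative configuration must be set. That relative configuration is the real difficulty. Each centre bears H, CH3 and CH2Ar, which are similar in size, no heteroatom, carbonyl group or ring is near enough to steer an open-chain reaction, and the meso and racemic forms would be hard to separate at the end. The fragile points are three: the electron-rich 2,6-dimethoxyphenols (one-electron oxidants give phenoxyl radicals and quinone methides), any cation at C7 (the other ring would capture it to give an aryltetralin), and the central C4–O bond of each 1,2,3-trioxygenated ring (lost under dissolving-metal conditions). The key step exploits three features together: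

- the mirror symmetry through the midpoint of C8–C8';
- the fact that C7 and C7' are both benzylic, so an extra C7–C7' bond can be put in and later removed by hydrogenolysis;
- the free para oxygens O4 (ring A) and O4' (ring B), which can be tied by a temporary tether.

With that bond and tether in place, C7–C8–C8'–C7' is a cyclobutane, the meso relation becomes a cis relation of two ring methyl groups, and the ring is the syn head-to-head [2+2] dimer of two (E)-propenylarene halves.

## Logic of the disconnections

The route in one sentence: a tether-enforced, syn head-to-head [2+2] photocycloaddition of 4 builds a cyclobutane whose surplus bond is removed afterwards. That sentence does not fit an oxidative 8–8' coupling, a furan hydrogenation or an aryl/alkyl coupling.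

**7 ⇒ 6 ⇒ 5 (reconnection).** Nothing in 7 is cut at first. A bond C7–C7' is added (6), and O4 and O4' are bridged by an o-xylylene unit (5). In the forward direction the bonds cut are C7–C7' and the two O–CH2 bonds of the bridge. All three are benzylic and answer to the same hydrogenolysis. The reason is that an acyclic erythro/threo problem with no handle becomes a cis/trans problem on a four-membered ring. The gain is that C8 and C8' become part of a rigid, mirror-symmetric ring that a single cycloaddition can make. The demand is that only the doubly benzylic ring bond breaks (not C7–C8 or C8–C8') and that the C8–H and C8'–H bonds stay untouched.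

**5 ⇒ 4 (key disconnection).** C8–C8' and C7–C7' are cut together as a retro-[2+2]. This removes four stereocentres, the cyclobutane and the macrocycle at once. What remains is a stereocentre-free, symmetric bis-alkene whose only stereochemical information is two E double bonds. The forward step must therefore be head-to-head, syn (aryl over aryl) and stereospecific with respect to both alkenes. Then aryl/aryl cis and aryl/methyl trans together force methyl/methyl cis.

**4 ⇒ 3.** No C–C bond is cut; each C7=C8 double bond is moved to C8=C9. The reason is that the allylarene, not the propenylarene, is the reliable article of commerce, and conjugation makes the shift downhill. The demand is high E geometry at both ends, because alkene geometry is what step 3 translates into configuration.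

**3 ⇒ 1 + 2.** The two O–CH2 bonds of the bridge are cut. This halves the molecule into two copies of 1 and one bis-electrophile 2, both purchasable. The demand is only clean O-alkylation of a hindered phenoxide.

## Other disconnections considered

**Alternative 1:** (the first that comes to mind) C8–C8' is cut alone, in the biomimetic sense.

- Forward key step: one-electron oxidation (FeCl3, Ag2O or a laccase with O2) of (E)-2,6-dimethoxy-4-(prop-1-en-1-yl)phenol A1, followed by radical–radical coupling at C8 to the bis(quinone methide) A2.
- Water would then capture A2 as the 2,5-diaryl-3,4-dimethyltetrahydrofuran A3, and the two benzylic C–O bonds would be hydrogenolysed.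
- Ground for rejection: the coupling of two free radicals has an early, open transition state in which nothing links the two prochiral C8 faces. Like and unlike combinations should be close in energy, so a meso/racemic mixture is expected.
- Coupling at O4 (8–O–4') also competes, and the C8–H of A2 is acidified towards tautomerisation.
- The chosen plan forms the same bond from the same C6–C3 unit but ties the two faces together.

**Alternative 2:** C8–C8' is cut in the polar sense, and both stereocentres are flattened into an aromatic ring.

- Forward key step: the enolate of 1-[4-(benzyloxy)-3,5-dimethoxyphenyl]propan-1-one A4 would be alkylated with its 2-bromo derivative A5 to the 1,4-diketone A6.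
- A6 would be cyclodehydrated to the furan A7, hydrogenated to the all-cis tetrahydrofuran A8, and hydrogenolysed.
- The stereochemical idea (cis delivery of hydrogen to a flat ring) is sound.
- Ground for rejection: it needs roughly twice as many steps, and it installs oxygen at C7 and C7' only to remove it again.
- It also requires all four hydrogens to reach a tetrasubstituted, diaryl-conjugated furan from one face without desorption. Any premature C–O hydrogenolysis passes through enolisable or styrene-type species that can epimerise C8.

**Alternative 3:** C8–C8' is cut as a reductive union of two allylarenes on a metal, with C9 and C9' as the carbon–metal termini.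

- Forward key step: the benzyl ether A9 of 1 would react with the zirconocene equivalent from Cp2ZrCl2 and n-BuLi (2 equiv) to give the 3,4-bis(arylmethyl)zirconacyclopentane A10.
- Protonolysis of the two C–Zr bonds would turn C9 and C9' into methyl groups.
- This is the shortest conceivable route and joins two carbons of like polarity.
- Ground for rejection: metallacycle formation is reversible and should settle on the trans-3,4-disubstituted ring, where the two arylmethyl groups avoid each other. Trans on that ring maps onto the threo, racemic butane A11, which is the wrong diastereomer.
- A para,para' tether would not help, because the CH2 spacers decouple the arenes from C8 and C8'.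

Key step: step 3

Assumption: because the two aryl groups are identical, the (2R,3S) configuration in the SMILES is read as the achiral meso compound, so no enantioselective element is planned.

## Route

Step 1
Reactants: 1 4-allyl-2,6-dimethoxyphenol (2.1 equiv); 2 1,2-bis(bromomethyl)benzene (1 equiv)
Product: 3 1,2-bis[(4-allyl-2,6-dimethoxyphenoxy)methyl]benzene
Conditions: K2CO3, DMF, 60 °C
Reagents that add atoms: none
Why: Twofold Williamson ether synthesis: the phenoxide of 1 is flanked by two methoxy groups but still reacts at oxygen with a primary benzylic bromide by SN2, as in routine O-benzylation of syringyl phenols, and a slight excess of 1 drives both ends to completion. No stereocentre is formed.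

Step 2
Reactants: 3 1,2-bis[(4-allyl-2,6-dimethoxyphenoxy)methyl]benzene
Product: 4 1,2-bis{[2,6-dimethoxy-4-((E)-prop-1-en-1-yl)phenoxy]methyl}benzene
Conditions: RuHCl(CO)(PPh3)3 (2 mol %), PhMe, 90 °C; silica plug, recrystallisation
Reagents that add atoms: none
Why: Ruthenium-hydride-catalysed alkene isomerisation (migratory insertion, then β-hydride elimination) moves each double bond into conjugation with its electron-rich ring, and the reversible process settles on the thermodynamically preferred E geometry. The neutral conditions leave the aryl benzyl ethers untouched, and recrystallisation of the symmetric product should remove residual E,Z material, which matters because alkene geometry is the stereochemical information used in step 3.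

Step 3
Reactants: 4 1,2-bis{[2,6-dimethoxy-4-((E)-prop-1-en-1-yl)phenoxy]methyl}benzene
Product: 5 cyclobutane-bridged dioxa[2.6]paracyclophane: (1R,2S,3R,4S)-3,4-dimethylcyclobutane (meso; r-1,c-2-diaryl-t-3,t-4-dimethyl) whose two 3,5-dimethoxy-1,4-phenylene rings on C1 and C2 are joined through their para oxygens by the o-xylylene unit
Conditions: hν (high-pressure Hg lamp, Pyrex filter, λ > 300 nm), Ar-sparged PhMe (1–2 mM), 5–10 °C
Reagents that add atoms: none
Why: Direct excitation of one (E)-β-methylstyrene chromophore of 4 populates its planar, comparatively long-lived S1 state, which the six-atom para,para' tether lets fold onto the ground-state partner as a face-to-face intramolecular excimer that collapses by a suprafacial–suprafacial [π2s+π2s] cycloaddition, forming C8–C8' and C7–C7' together. The closest known reaction type is the intramolecular [2+2] photocycloaddition of α,ω-bis(4-vinylphenyl)alkanes and bis(4-vinylphenoxy) ethers to cis-cyclobutane-bridged [2.n]paracyclophanes, together with the syn head-to-head singlet photodimerisation of anethole-type alkenes. Two rings close: the cyclobutane by the concerted four-centre addition, and as its consequence a 16-membered (shortest path) paracyclophane ring, a macrocyclisation whose modest strain is paid for by the photon. Head-to-head regiochemistry and the cis relation of C7 and C7' are fixed by the tether, whose oxygens can span only an estimated 3–5 Å, which brackets the sandwich spacing, whereas the anti head-to-head and head-to-tail alignments would hold them about 10 Å apart. C8 and C8' are fixed by stereospecificity: each E alkene keeps its aryl and methyl groups trans across the new ring, so two aryl groups on one face force both methyl groups onto the other face, cis to each other, which is the meso relation of 7. The central alkoxy group of a 1,2,3-trioxygenated arene stands perpendicular to its ring, so both O–CH2 bonds already point towards the partner ring and favour the sandwich. The selectivity needed is cycloaddition over E-to-Z photoisomerisation, intersystem crossing to a stepwise triplet path and intermolecular dimerisation, and it is secured by the intramolecular excimer, high dilution, exclusion of oxygen and triplet sensitisers, a cool non-polar medium, and the λ > 300 nm cut-off, where 4 absorbs but the non-conjugated arenes of 5 should not.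

Step 4
Reactants: 5 cyclobutane-bridged dioxa[2.6]paracyclophane
Product: 7 meso-4,4'-[(2R,3S)-2,3-dimethylbutane-1,4-diyl]bis(2,6-dimethoxyphenol), via cis-diarylcyclobutane bisphenol 6 (not isolated)
Conditions: H2 (5 bar), 10% Pd/C, EtOH–AcOH (9:1), 60 °C
Reagents that add atoms: none
Why: O-Benzyl hydrogenolysis first frees both phenols and removes the tether to give 6; the same catalyst should then cleave C7–C7', the only C–C bond that is at once doubly benzylic, part of a four-membered ring (about 26 kcal/mol of strain) and eclipsed by two cis aryl groups, which is the known catalytic hydrogenolysis of 1,2-diarylcyclobutanes to 1,4-diarylbutanes. C7 and C7' become CH2 groups so their configuration is erased, while C8 and C8' are not touched, and the cis-dimethyl relation of the ring becomes the (2R,3S) meso relation.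

## Compound list

1 | 4-allyl-2,6-dimethoxyphenol | C=CCc1cc(OC)c(O)c(OC)c1 | starting material
2 | 1,2-bis(bromomethyl)benzene | BrCc1ccccc1CBr | starting material
3 | 1,2-bis[(4-allyl-2,6-dimethoxyphenoxy)methyl]benzene | C=CCc1cc(OC)c(OCc2ccccc2COc2c(OC)cc(CC=C)cc2OC)c(OC)c1 | intermediate
4 | 1,2-bis{[2,6-dimethoxy-4-((E)-prop-1-en-1-yl)phenoxy]methyl}benzene | C/C=C/c1cc(OC)c(OCc2ccccc2COc2c(OC)cc(/C=C/C)cc2OC)c(OC)c1 | intermediate
5 | o-xylylene-tethered (1R,2S,3R,4S)-1,2-bis(3,5-dimethoxy-4-oxyphenyl)-3,4-dimethylcyclobutane (dioxa[2.6]paracyclophane, meso) | C[C@@H]1[C@H](C)[C@@H](c2cc(OC)c3c(OC)c2)[C@H]1c2cc(OC)c(c(OC)c2)OCc2ccccc2CO3 | intermediate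
6 | 4,4'-[(1R,2S,3R,4S)-3,4-dimethylcyclobutane-1,2-diyl]bis(2,6-dimethoxyphenol) (meso, not isolated) | C[C@@H]1[C@H](C)[C@@H](c2cc(OC)c(O)c(OC)c2)[C@H]1c3cc(OC)c(O)c(OC)c3 | intermediate
7 | meso-4,4'-[(2R,3S)-2,3-dimethylbutane-1,4-diyl]bis(2,6-dimethoxyphenol) | COc1cc(C[C@@H](C)[C@@H](C)Cc2cc(OC)c(O)c(OC)c2)cc(OC)c1O | target

## Step count and least certain steps

Total step count: 4. Longest linear sequence: 4 (1 → 3 → 4 → 5 → 7).

**Step 3 (key step).**

- The most likely failure is excited-state leakage. E-to-Z photoisomerisation, or intersystem crossing to a stepwise triplet 1,4-biradical, could compete with collapse of the excimer. An E,Z pairing or bond rotation before ring closure would then erode the cis-dimethyl relation.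
- A second risk is photohomolysis of the ArO–CH2Ar bonds. These stand perpendicular to their rings and are weak relative to the photon energy.
- A third risk is oligomerisation if the dilution is insufficient.
- A partial safeguard is that 5 is mirror-symmetric while the product of an E,Z pairing is not, so purification at this stage should be possible.
- Fallback, from 4 and back at 5: the excited-state manifold is abandoned and the same ring is closed as a hole-catalysed (radical-cation) [2+2] cycloaddition under visible light. The reagents would be 2,4,6-tris(4-methoxyphenyl)pyrylium tetrafluoroborate as photo-oxidant and naphthalene as electron relay, in CH2Cl2 at low temperature.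
- This is the known cyclodimerisation of anethole-type alkenes. No alkene excited state is populated, so E-to-Z isomerisation has no channel, since radical cations relax towards E. No UV light reaches the aryl benzyl ethers.
- The tether still excludes the anti dimer that this manifold prefers when untethered. The path is more stepwise, so the sandwich enforced by the tether carries the whole stereochemical burden. No new compound is made.

**Step 4.**

- The most likely failure is slow C–C hydrogenolysis once the tether, and with it the cyclophane strain, has gone, so that the reaction stalls at 6.
- At higher temperature, reversible β-hydride elimination of surface-bound benzylic palladium alkyls could exchange the C8–H bond and scramble the meso relation.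
- Dissolving-metal cleavage is not an option, because it would remove the central oxygen of the trioxygenated rings.
- Fallback, from 5 and back at 7: C7–C7' is cut oxidatively instead of reductively. One-electron photo-oxidation of 5 (the same pyrylium salt, O2, blue LED, CH2Cl2, low temperature) should open the strained bond to the 1,4-distonic radical cation.
- Triplet oxygen would trap this intermediate as the tethered cis-4,5-dimethyl-3,6-diaryl-1,2-dioxane F1. This is the known endoperoxidation of cyclobutane-derived 1,4-radical cations.
- H2, Pd/C in EtOH–AcOH would then cleave the O–O bond, the two electron-rich benzylic C–O bonds and the tether. These are all much easier hydrogenolyses than that of a C–C bond, and C8 and C8' remain spectators.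

**Step 2.**

- The most likely failure is incomplete migration at one of the two ends, or residual Z geometry. The statistical weight of this error is doubled in a bis-alkene, and it feeds directly into the wrong diastereomer in step 3.
- Fallback, from 1 and back at 4: the double bond is moved before the halves are joined. A prototropic shift (KOH, diethylene glycol, 150 °C) would convert 1 into (E)-2,6-dimethoxy-4-(prop-1-en-1-yl)phenol F2.
- F2 carries a single alkene, so the minor geometric isomer can be removed at the monomer stage by crystallisation or chromatography on AgNO3-impregnated silica.
- Twofold Williamson etherification of F2 with 2 (K2CO3, DMF, 60 °C) then gives 4.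

## Further compounds

F0 | step 3 | none | none
F1 | step 4 | o-xylylene-tethered cis-4,5-dimethyl-3,6-bis(3,5-dimethoxy-4-oxyphenyl)-1,2-dioxane (configuration at C3 and C6 immaterial) | C[C@@H]1[C@H](C)C(c2cc(OC)c3c(OC)c2)OOC1c2cc(OC)c(c(OC)c2)OCc2ccccc2CO3
F2 | step 2 | (E)-2,6-dimethoxy-4-(prop-1-en-1-yl)phenol | C/C=C/c1cc(OC)c(O)c(OC)c1
A1 | alternative 1 | (E)-2,6-dimethoxy-4-(prop-1-en-1-yl)phenol | C/C=C/c1cc(OC)c(O)c(OC)c1
A2 | alternative 1 | 8–8' bis(quinone methide) dimer (meso/racemic mixture expected) | O=C1C(OC)=CC(=CC(C)C(C)C=C2C=C(OC)C(=O)C(OC)=C2)C=C1OC
A3 | alternative 1 | 2,5-bis(4-hydroxy-3,5-dimethoxyphenyl)-3,4-dimethyltetrahydrofuran (stereoisomer mixture expected) | CC1C(C)C(c2cc(OC)c(O)c(OC)c2)OC1c1cc(OC)c(O)c(OC)c1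
A4 | alternative 2 | 1-[4-(benzyloxy)-3,5-dimethoxyphenyl]propan-1-one | CCC(=O)c1cc(OC)c(OCc2ccccc2)c(OC)c1
A5 | alternative 2 | 1-[4-(benzyloxy)-3,5-dimethoxyphenyl]-2-bromopropan-1-one (racemic) | CC(Br)C(=O)c1cc(OC)c(OCc2ccccc2)c(OC)c1
A6 | alternative 2 | 1,4-bis[4-(benzyloxy)-3,5-dimethoxyphenyl]-2,3-dimethylbutane-1,4-dione (diastereomer mixture) | CC(C(C)C(=O)c1cc(OC)c(OCc2ccccc2)c(OC)c1)C(=O)c1cc(OC)c(OCc2ccccc2)c(OC)c1
A7 | alternative 2 | 2,5-bis[4-(benzyloxy)-3,5-dimethoxyphenyl]-3,4-dimethylfuran | Cc1c(C)c(-c2cc(OC)c(OCc3ccccc3)c(OC)c2)oc1-c1cc(OC)c(OCc2ccccc2)c(OC)c1
A8 | alternative 2 | all-cis-2,5-bis(4-hydroxy-3,5-dimethoxyphenyl)-3,4-dimethyltetrahydrofuran (meso) | C[C@H]1[C@@H](C)[C@@H](c2cc(OC)c(O)c(OC)c2)O[C@H]1c1cc(OC)c(O)c(OC)c1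
A9 | alternative 3 | 5-allyl-2-(benzyloxy)-1,3-dimethoxybenzene | C=CCc1cc(OC)c(OCc2ccccc2)c(OC)c1
A10 | alternative 3 | trans-3,4-bis{[4-(benzyloxy)-3,5-dimethoxyphenyl]methyl}-1,1-bis(cyclopentadienyl)zirconacyclopentane (racemic, one enantiomer drawn) | [cH-]1cccc1.[cH-]1cccc1.[Zr+2]1C[C@@H](Cc2cc(OC)c(OCc3ccccc3)c(OC)c2)[C@H](Cc2cc(OC)c(OCc3ccccc3)c(OC)c2)C1
A11 | alternative 3 | rac-(2S,3S)-1,4-bis[4-(benzyloxy)-3,5-dimethoxyphenyl]-2,3-dimethylbutane (threo, one enantiomer drawn) | C[C@@H](Cc1cc(OC)c(OCc2ccccc2)c(OC)c1)[C@H](Cc1cc(OC)c(OCc2ccccc2)c(OC)c1)C
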